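The plan rests on cutting C5–C6 of the docosanoyl chain. This is a plain CH2–CH2 bond inside the unbranched, heteroatom-free segment C2–C22, remote from the ester carbonyl C1 and from the benzene ring. One mixed Kolbe electrolysis forges this bond: stearic acid supplies C6–C22 as a heptadecyl radical, and an adipic half-ester supplies C1–C5 as a 4-(alkoxycarbonyl)butyl radical. The electrolysis precursor already contains the finished 3-arylpropyl ester C–O bond and the para-disubstituted benzene ring. Its phenol is masked as an electron-poor tert-butyl carbonate, and it ends in a free carboxyl group. No ring is closed, and the target has no stereocentre.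

Key step: step 4

Remark on the chemistry: the SMILES holds no stereocentre and no stereogenic double bond, so the compound is achiral and the request for a single enantiomer is met without any stereocontrol.

Step 1
Reactants: 1 3-(4-hydroxyphenyl)propan-1-ol
Product: 3 tert-butyl 4-(3-hydroxypropyl)phenyl carbonate, via sodium phenolate 2 (not isolated)
Conditions: NaOH (1.05 equiv), Boc2O (1.05 equiv), THF/H2O, 0 °C to rt
Reagents that add atoms: di-tert-butyl dicarbonate, CC(C)(C)OC(=O)OC(=O)OC(C)(C)C
Why: Schotten–Baumann-type O-acylation in which one equivalent of hydroxide ionises only the phenol (pKa about 10), so 2 alone attacks Boc2O and the neutral primary alcohol stays free, and the hindered, electron-withdrawing tert-butyl carbonate is preferred to a simple aryl ester because it resists acyl transfer to alcohols both in the DMAP-catalysed coupling and in the warm carboxylate-buffered methanol of the electrolysis.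

Step 2
Reactants: 3 tert-butyl 4-(3-hydroxypropyl)phenyl carbonate; 4 6-(benzyloxy)-6-oxohexanoic acid (adipic acid monobenzyl ester)
Product: 6 benzyl 3-{4-[(tert-butoxycarbonyl)oxy]phenyl}propyl hexanedioate, via O-acylisourea 5 (not isolated)
Conditions: EDC·HCl (1.3 equiv), DMAP (0.1 equiv), CH2Cl2, 0 °C to rt
Reagents that add atoms: none
Why: Steglich esterification in which acid 4 adds to the carbodiimide to give 5 and DMAP relays the acyl group to the only free hydroxyl of 3, which forms the alkyl ester C–O bond of the target under near-neutral conditions that leave the benzyl ester and the aryl carbonate alone.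

Step 3
Reactants: 6 benzyl 3-{4-[(tert-butoxycarbonyl)oxy]phenyl}propyl hexanedioate
Product: 7 6-(3-{4-[(tert-butoxycarbonyl)oxy]phenyl}propoxy)-6-oxohexanoic acid
Conditions: H2 (1 atm), 10% Pd/C, EtOAc, rt
Reagents that add atoms: none
Why: Catalytic hydrogenolysis cleaves only the benzylic C–O bond of the benzyl ester, because the oxygen of the other ester sits three carbons away from its ring, the aryl tert-butyl carbonate has no benzylic C–O bond, and the aprotic solvent rules out transesterification.

Step 4
Reactants: 7 6-(3-{4-[(tert-butoxycarbonyl)oxy]phenyl}propoxy)-6-oxohexanoic acid; 8 stearic acid (octadecanoic acid)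
Product: 11 3-{4-[(tert-butoxycarbonyl)oxy]phenyl}propyl docosanoate, via heptadecyl radical 9 (not isolated), via ester-bearing butyl radical 10 (not isolated)
Conditions: 8 (5 equiv), NaOMe (5 mol% of total acid, added to 8 first), MeOH, 45–50 °C, undivided cell, smooth Pt/Pt, ca. 0.2 A cm−2, periodic polarity reversal, 7 fed in portions, stopped while still acidic
Reagents that add atoms: none
Why: At smooth platinum under high current density the small carboxylate fraction of 7 and 8 packs onto the anode, each carboxylate loses one electron and CO2, and the primary radicals 9 (C17) and 10 (C5) born side by side at the surface combine to the C5–C6 sigma bond of the C22 chain (17 + 5 = 22 carbons), while acid protons are discharged as H2 at the cathode. The closest known reaction type is exactly this one, the crossed Kolbe chain extension of a fatty acid by a dicarboxylic acid half-ester, applied here to a half-ester whose alcohol part carries a masked phenol. No ring is closed and no stereocentre is created, so no closure mode and no controlling element come into play. Cross- over homo-coupling is statistical and is secured by the fivefold excess of cheap 8 and the portionwise feed of 7, so that 10 meets mainly 9, and the two homo-dimers (a C34 alkane and a symmetrical C10 diester) lie far from 11 in polarity. Radical coupling over further oxidation to carbocations is secured because both radicals are primary, unbranched and without alpha-heteroatom, and carboxylate over arene oxidation because the ring oxygen is acylated and electron-poor and the adsorbed carboxylate film keeps the ring away from the metal. An acid reserve kept throughout (base is given to 8 before 7 enters, current is cut before neutrality) means that no methoxide builds up to attack the aryl carbonate or to transesterify the arylpropyl ester.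

Step 5
Reactants: 11 3-{4-[(tert-butoxycarbonyl)oxy]phenyl}propyl docosanoate
Product: 12 3-(4-hydroxyphenyl)propyl docosanoate
Conditions: TFA/CH2Cl2 (1:4), 0 °C to rt, open to a bubbler
Reagents that add atoms: none
Why: Acidolytic Boc cleavage in which protonation of the carbonate triggers alkyl–oxygen fission with loss of isobutene and CO2, while the primary alkyl docosanoate cannot ionise in this way and is inert to anhydrous TFA, so no base or nucleophile that could cleave or move the C22 acyl group is present, and the waxy substrate stays dissolved in CH2Cl2.

Compound list
1 | 3-(4-hydroxyphenyl)propan-1-ol | OCCCc1ccc(O)cc1 | starting material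
2 | sodium 4-(3-hydroxypropyl)phenolate (not isolated) | [Na+].[O-]c1ccc(CCCO)cc1 | intermediate
3 | tert-butyl 4-(3-hydroxypropyl)phenyl carbonate | CC(C)(C)OC(=O)Oc1ccc(CCCO)cc1 | intermediate
4 | 6-(benzyloxy)-6-oxohexanoic acid (adipic acid monobenzyl ester) | OC(=O)CCCCC(=O)OCc1ccccc1 | starting material
5 | O-acylisourea from 4 and EDC (not isolated) | CCN=C(NCCCN(C)C)OC(=O)CCCCC(=O)OCc1ccccc1 | intermediate
6 | benzyl 3-{4-[(tert-butoxycarbonyl)oxy]phenyl}propyl hexanedioate | CC(C)(C)OC(=O)Oc1ccc(CCCOC(=O)CCCCC(=O)OCc2ccccc2)cc1 | intermediate
7 | 6-(3-{4-[(tert-butoxycarbonyl)oxy]phenyl}propoxy)-6-oxohexanoic acid | CC(C)(C)OC(=O)Oc1ccc(CCCOC(=O)CCCCC(=O)O)cc1 | intermediate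
8 | stearic acid (octadecanoic acid) | CCCCCCCCCCCCCCCCCC(=O)O | starting material
9 | heptadecyl radical (not isolated) | CCCCCCCCCCCCCCCC[CH2] | intermediate
10 | 5-(3-{4-[(tert-butoxycarbonyl)oxy]phenyl}propoxy)-5-oxopentyl radical (not isolated) | [CH2]CCCC(=O)OCCCc1ccc(OC(=O)OC(C)(C)C)cc1 | intermediate
11 | 3-{4-[(tert-butoxycarbonyl)oxy]phenyl}propyl docosanoate | CCCCCCCCCCCCCCCCCCCCCC(=O)OCCCc1ccc(OC(=O)OC(C)(C)C)cc1 | intermediate
12 | 3-(4-hydroxyphenyl)propyl docosanoate | CCCCCCCCCCCCCCCCCCCCCC(=O)OCCCc1ccc(O)cc1 | target

Total step count: 5
Longest linear sequence: 5 steps (1 → 3 → 6 → 7 → 11 → 12)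

Steps most likely to fail

**1. Step 4.**
- What may go wrong: the anode may attack the aromatic ring or its benzylic C–H bonds in competition with carboxylate oxidation. Waxy hydrocarbon may coat the platinum. The carbonate may slowly methanolyse once the bath loses its acid reserve. Material is also lost statistically to homo-coupling.
- Fallback: the arene is kept out of the cell altogether. Setting out from 4 and 8, the same crossed Kolbe electrolysis is run on the benzyl half-ester itself and should give benzyl docosanoate F1. Hydrogenolysis (H2, Pd/C, EtOAc/THF) frees docosanoic acid F2. EDC/DMAP esterification of F2 with alcohol 3 comes back to the route at 11. The C5–C6 bond is still made anodically, but on a simple half-ester of the long-established substrate class.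

**2. Step 1.**
- What may go wrong: the two hydroxyl groups may be incompletely discriminated, so that carbonate also forms at the alcohol. The fresh aryl carbonate may also hydrolyse in the alkaline phase.
- Fallback: the order of events is inverted, so no selective acylation of a phenol is needed. Setting out from 1 and 4, a Mitsunobu esterification (PPh3, DIAD, THF, 0 °C) should give benzyl 3-(4-hydroxyphenyl)propyl hexanedioate F3. Only the aliphatic alcohol gives an oxyphosphonium ion open to SN2 displacement, and the far more acidic carboxylic acid outcompetes the phenol as nucleophile. The single remaining hydroxyl of F3 is then carbonated with Boc2O and catalytic DMAP in CH2Cl2, which comes back to the route at 6.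

**3. Step 5.**
- What may go wrong: the tert-butyl cation may be captured by the electron-rich ring of the liberated phenol (ortho C-alkylation).
- Fallback: the cleavage mode is switched from acid-induced alkyl–oxygen fission to aminolysis at the carbonate carbonyl, so no carbocation is generated. Setting out from 11, piperidine in CH2Cl2 at rt takes over the Boc group from the good aryloxide leaving group. The unactivated alkyl docosanoate does not undergo aminolysis at this temperature. The route is rejoined at 12, and no compound outside the list is made (F0).

Further compounds
F1 | step 4 | benzyl docosanoate | CCCCCCCCCCCCCCCCCCCCCC(=O)OCc1ccccc1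
F2 | step 4 | docosanoic acid | CCCCCCCCCCCCCCCCCCCCCC(=O)O
F3 | step 1 | benzyl 3-(4-hydroxyphenyl)propyl hexanedioate | Oc1ccc(CCCOC(=O)CCCCC(=O)OCc2ccccc2)cc1
F0 | step 5 | none | none
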